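The route rests on cutting the C6–O1 and C6–OMe bonds of the 1,2-dioxane. C6 is a methoxy peroxyketal carbon whose OMe lies cis to the C3 side chain, that is, axial in the chair that keeps both carbon chains equatorial. This anomerically favoured arrangement can be reached by equilibration from C3 alone. One acid-mediated operation in methanol therefore closes the ring and sets C6, starting from an open-chain (S)-γ-hydroperoxy ketone (OOH at C3, C=O at C6, terminal alkyne, silylated C1 alcohol). C3 is set beforehand by SN2 peroxide transfer with inversion on a chiral-pool-derived mesylate whose ketone is masked as a dimethyl ketal. The enyne chain follows by Sonogashira coupling.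

Key step: step 11

Remarks on the chemistry (assumptions and design choices, target numbering O1–O2–C3–C4–C5–C6 throughout):
- The hydroperoxide carbon (C3) and the ketone carbon (C6) are 1,4-related, so the key-step substrate is a γ-hydroperoxy ketone. The (3S,6R) product has OMe cis to the C3 substituent, which matches the target SMILES.
- The ketone is not left free beside the C3 sulfonate. Under a basic peroxide nucleophile a γ-sulfonyloxy ketone can close to a cyclopropyl ketone (enolate C-alkylation) or to a 2-peroxytetrahydrofuran (peroxide addition to C=O, then 5-exo O-alkylation). It is therefore carried as its dimethyl ketal and released together with the hydroperoxide just before the key step.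
- The acetylenic C–H is more acidic than the hydrazone α-C–H, so the hydrazone is deprotonated twice instead of being protected.
- Assumption: compound 1 is bought as the commercial acetonide of (S)-butane-1,2,4-triol.

Step 1
Reactants: 1 (S)-2-(2,2-dimethyl-1,3-dioxolan-4-yl)ethan-1-ol
Product: 2 (S)-tert-butyl[2-(2,2-dimethyl-1,3-dioxolan-4-yl)ethoxy]diphenylsilane
Conditions: TBDPSCl, imidazole, CH2Cl2, 0 °C → rt
Reagents that add atoms: tert-butyl(chloro)diphenylsilane, CC(C)(C)[Si](Cl)(c1ccccc1)c1ccccc1
Why: Imidazole-promoted silylation of the only free (primary) hydroxyl is routine and should give an ether that lasts until the fluoride step; the stereocentre is not involved.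

Step 2
Reactants: 2 (S)-tert-butyl[2-(2,2-dimethyl-1,3-dioxolan-4-yl)ethoxy]diphenylsilane
Product: 3 (S)-4-[(tert-butyldiphenylsilyl)oxy]butane-1,2-diol
Conditions: AcOH/H2O (4:1), rt
Reagents that add atoms: none
Why: Acid-catalysed acetal hydrolysis of a terminal isopropylidene group is much faster than cleavage of a primary TBDPS ether, so the diol should be released with the (S) centre unchanged.

Step 3
Reactants: 3 (S)-4-[(tert-butyldiphenylsilyl)oxy]butane-1,2-diol
Product: 5 (S)-tert-butyl[2-(oxiran-2-yl)ethoxy]diphenylsilane, via primary tosylate 4 (not isolated)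
Conditions: TsCl, Et3N, Bu2SnO (cat.), CH2Cl2, 0 °C → rt; then K2CO3, MeOH, rt
Reagents that add atoms: none
Why: Tin-catalysed sulfonylation should select the primary hydroxyl, and the secondary alkoxide then closes the oxirane by intramolecular Williamson substitution at CH2, so the C–O bond at the stereocentre is never broken and (S) is retained.

Step 4
Reactants: 6 hept-6-yn-2-one
Product: 7 (E)-hept-6-yn-2-one N,N-dimethylhydrazone
Conditions: Me2NNH2, AcOH (cat.), EtOH, reflux
Reagents that add atoms: 1,1-dimethylhydrazine, CN(C)N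
Why: Hydrazone condensation of a methyl ketone is reliable and provides the azaenolate precursor that is deprotonated on the methyl side.

Step 5
Reactants: 7 (E)-hept-6-yn-2-one N,N-dimethylhydrazone; 5 (S)-tert-butyl[2-(oxiran-2-yl)ethoxy]diphenylsilane
Product: 10 (R)-1-[(tert-butyldiphenylsilyl)oxy]-3-hydroxyundec-10-yn-6-one, via dilithio azaenolate 8 (not isolated), via hydroxy hydrazone 9 (not isolated)
Conditions: LDA (2.1 equiv), THF, −78 → 0 °C; then 5, 0 °C → rt; then sat. aq. oxalic acid, Et2O, rt
Reagents that add atoms: water, O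
Why: Two equivalents of LDA remove first the acetylenic proton and then the methyl α-proton; the azaenolate carbon opens the terminal epoxide at CH2 (hydrazone azaenolate alkylation, SN2) while the lithium acetylide is inert to an unactivated epoxide, and mild acid hydrolysis returns the ketone. The stereocentre is not attacked, so its geometry is kept and only the CIP label changes from S to R.

Step 6
Reactants: 10 (R)-1-[(tert-butyldiphenylsilyl)oxy]-3-hydroxyundec-10-yn-6-one
Product: 11 (R)-1-[(tert-butyldiphenylsilyl)oxy]-6-oxoundec-10-yn-3-yl methanesulfonate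
Conditions: MsCl, Et3N, CH2Cl2, −20 → 0 °C
Reagents that add atoms: methanesulfonyl chloride, CS(=O)(=O)Cl
Why: Standard O-sulfonylation of the secondary hydroxyl of the open-chain form leaves the C–O bond intact (retention, R), and ring–chain tautomerism of 10 does not interfere because only this hydroxyl is sulfonylated.

Step 7
Reactants: 11 (R)-1-[(tert-butyldiphenylsilyl)oxy]-6-oxoundec-10-yn-3-yl methanesulfonate
Product: 12 (R)-1-[(tert-butyldiphenylsilyl)oxy]-6,6-dimethoxyundec-10-yn-3-yl methanesulfonate
Conditions: MeOTMS, TMSOTf (cat.), CH2Cl2, −78 °C; pyridine quench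
Reagents that add atoms: methoxytrimethylsilane, CO[Si](C)(C)C
Why: TMSOTf-catalysed silyl-transfer ketalisation is aprotic and run cold, so the secondary mesylate should survive, and the ketal removes the enolisable, electrophilic carbonyl before the basic displacement.

Step 8
Reactants: 13 2,3-dimethylbut-2-ene
Product: 14 2-hydroperoxy-2-methoxypropane (2-methoxyprop-2-yl hydroperoxide)
Conditions: O3, MeOH/CH2Cl2, −78 °C
Reagents that add atoms: ozone, [O-][O+]=O; methanol, CO
Why: Ozonolysis of a tetrasubstituted alkene in methanol (Criegee mechanism) traps the carbonyl oxide as the α-methoxy hydroperoxide, a protected hydroperoxide nucleophile that is not a stock item.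

Step 9
Reactants: 12 (R)-1-[(tert-butyldiphenylsilyl)oxy]-6,6-dimethoxyundec-10-yn-3-yl methanesulfonate; 14 2-hydroperoxy-2-methoxypropane
Product: 15 (S)-tert-butyl({6,6-dimethoxy-3-[(2-methoxypropan-2-yl)peroxy]undec-10-yn-1-yl}oxy)diphenylsilane
Conditions: 14 (2 equiv), CsOH·H2O (1.5 equiv), DMF, 0 °C → rt
Reagents that add atoms: none
Why: The caesium peroxide anion is a weakly basic α-effect nucleophile that should displace the secondary mesylate by SN2 with inversion, turning the (R)-sulfonate into the (S)-peroxide; the ketal, silyl ether and alkyne offer no competing site.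

Step 10
Reactants: 15 (S)-tert-butyl({6,6-dimethoxy-3-[(2-methoxypropan-2-yl)peroxy]undec-10-yn-1-yl}oxy)diphenylsilane
Product: 16 (S)-1-[(tert-butyldiphenylsilyl)oxy]-3-hydroperoxyundec-10-yn-6-one
Conditions: AcOH/THF/H2O (3:1:1), rt
Reagents that add atoms: water, O
Why: The peroxyketal protecting group and the dimethyl ketal are both acetal-type functions that should hydrolyse in dilute aqueous acetic acid without touching the C3–O bond (S retained) or the TBDPS ether; the product is in ring–chain equilibrium, which is harmless because step 11 runs through the ring form.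

Step 11
Reactants: 16 (S)-1-[(tert-butyldiphenylsilyl)oxy]-3-hydroperoxyundec-10-yn-6-one
Product: 18 tert-butyl{2-[(3S,6R)-6-methoxy-6-(pent-4-yn-1-yl)-1,2-dioxan-3-yl]ethoxy}diphenylsilane, via cyclic peroxyhemiketal 17 (not isolated)
Conditions: CSA (10 mol %), MeOH, 3 Å MS, rt; Et3N quench
Reagents that add atoms: methanol, CO
Why: The terminal oxygen of the C3 hydroperoxide adds to the protonated C6 ketone in a 6-exo-trig closure to give the 1,2-dioxan-3-ol 17, which loses water by ionisation at C6 and is captured by methanol, so C6–O1 and C6–OMe are formed and the ring is closed in one operation. The closest known reaction type is the acid-catalysed ring closure of γ-hydroperoxy ketones to cyclic peroxyhemiketals and their exchange with alcohols to 3-alkoxy-1,2-dioxanes. Every stage is reversible, so C6 is set under thermodynamic control: the chair with the C3 side chain and the C6 pentynyl chain equatorial and the methoxy group axial (anomeric stabilisation by the O1 lone pair) is the (3S,6R) isomer, and axial capture of the half-chair cation should lead to the same isomer kinetically. The controlling element is the fixed C3 centre, which is untouched because no bond to C3 is broken. The step needs ring peroxyketal over open-chain dimethyl ketal and cis over trans at C6; the 1,4-relationship of OOH and C=O (six-membered ring) and the anomeric preference secure both, while the TBDPS ether and the terminal alkyne should be inert to catalytic CSA in methanol at room temperature.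

Step 12
Reactants: 19 dec-9-yn-1-ol
Product: 21 (E)-10-iododec-9-en-1-ol, via alkenylzirconocene 20 (not isolated)
Conditions: Cp2Zr(H)Cl (2.2 equiv), THF, rt, dark; then I2, 0 °C
Reagents that add atoms: iodine, II
Why: The first equivalent of Schwartz reagent converts the hydroxyl into a zirconium alkoxide, the second adds syn across the alkyne with zirconium at the terminal carbon, and iodinolysis with retention should give only the (E)-iodoalkene (hydrozirconation–iodination).

Step 13
Reactants: 21 (E)-10-iododec-9-en-1-ol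
Product: 22 (E)-10-iododec-9-enal
Conditions: Dess–Martin periodinane, CH2Cl2, rt
Reagents that add atoms: none
Why: Dess–Martin oxidation stops at the aldehyde and leaves the iodoalkene untouched.

Step 14
Reactants: 22 (E)-10-iododec-9-enal
Product: 23 (E)-11-iodoundec-10-en-2-ol (racemic)
Conditions: MeMgBr, THF, −78 °C
Reagents that add atoms: methylmagnesium bromide, C[Mg]Br
Why: Grignard addition to the aldehyde is fast at −78 °C, where an alkenyl iodide does not exchange with MeMgBr; the new carbinol centre is racemic and is removed in the next step.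

Step 15
Reactants: 23 (E)-11-iodoundec-10-en-2-ol (racemic)
Product: 24 (E)-11-iodoundec-10-en-2-one
Conditions: Dess–Martin periodinane, CH2Cl2, rt
Reagents that add atoms: none
Why: Dess–Martin oxidation of the secondary alcohol gives the methyl ketone without affecting the alkene geometry.

Step 16
Reactants: 18 tert-butyl{2-[(3S,6R)-6-methoxy-6-(pent-4-yn-1-yl)-1,2-dioxan-3-yl]ethoxy}diphenylsilane; 24 (E)-11-iodoundec-10-en-2-one
Product: 25 tert-butyl(2-{(3S,6R)-6-methoxy-6-[(6E)-15-oxohexadec-6-en-4-yn-1-yl]-1,2-dioxan-3-yl}ethoxy)diphenylsilane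
Conditions: PdCl2(PPh3)2 (cat.), CuI (cat.), Et3N, THF, rt, degassed
Reagents that add atoms: none
Why: Sonogashira coupling of the terminal alkyne with the alkenyl iodide proceeds with retention of the (E) geometry at room temperature, conditions that a saturated dialkyl peroxyketal without an activated C3–H should tolerate; ketone and silyl ether are spectators.

Step 17
Reactants: 25 tert-butyl(2-{(3S,6R)-6-methoxy-6-[(6E)-15-oxohexadec-6-en-4-yn-1-yl]-1,2-dioxan-3-yl}ethoxy)diphenylsilane
Product: 26 2-{(3S,6R)-6-methoxy-6-[(6E)-15-oxohexadec-6-en-4-yn-1-yl]-1,2-dioxan-3-yl}ethan-1-ol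
Conditions: TBAF/AcOH (1:1), THF, 0 °C → rt
Reagents that add atoms: none
Why: Fluoride-driven desilylation (Si–F bond formation) buffered with acetic acid should free the primary alcohol without base-induced Kornblum–DeLaMare fragmentation at the C3–H of the peroxide.

Step 18
Reactants: 26 2-{(3S,6R)-6-methoxy-6-[(6E)-15-oxohexadec-6-en-4-yn-1-yl]-1,2-dioxan-3-yl}ethan-1-ol
Product: 28 2-{(3S,6R)-6-methoxy-6-[(6E)-15-oxohexadec-6-en-4-yn-1-yl]-1,2-dioxan-3-yl}acetic acid, via aldehyde 27 (not isolated)
Conditions: PhI(OAc)2, TEMPO (cat.), CH2Cl2, rt; then NaClO2, NaH2PO4, 2-methylbut-2-ene, t-BuOH/H2O, 0 °C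
Reagents that add atoms: sodium chlorite, [Na+].[O-]Cl=O
Why: Oxoammonium (TEMPO) oxidation to the aldehyde followed by Pinnick oxidation of the crude material keeps the medium mildly acidic, which should avoid β-elimination of the peroxide, and the alkene scavenger protects the enyne from hypochlorite.

Compound list
1 | (S)-2-(2,2-dimethyl-1,3-dioxolan-4-yl)ethan-1-ol | CC1(C)OC[C@H](CCO)O1 | starting material
2 | (S)-tert-butyl[2-(2,2-dimethyl-1,3-dioxolan-4-yl)ethoxy]diphenylsilane | CC1(C)OC[C@H](CCO[Si](c2ccccc2)(c2ccccc2)C(C)(C)C)O1 | intermediate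
3 | (S)-4-[(tert-butyldiphenylsilyl)oxy]butane-1,2-diol | OC[C@@H](O)CCO[Si](c1ccccc1)(c1ccccc1)C(C)(C)C | intermediate
4 | (S)-4-[(tert-butyldiphenylsilyl)oxy]-2-hydroxybutyl 4-methylbenzenesulfonate (primary tosylate, not isolated) | Cc1ccc(cc1)S(=O)(=O)OC[C@@H](O)CCO[Si](c1ccccc1)(c1ccccc1)C(C)(C)C | intermediate
5 | (S)-tert-butyl[2-(oxiran-2-yl)ethoxy]diphenylsilane | C1O[C@H]1CCO[Si](c1ccccc1)(c1ccccc1)C(C)(C)C | intermediate
6 | hept-6-yn-2-one | CC(=O)CCCC#C | starting material
7 | (E)-hept-6-yn-2-one N,N-dimethylhydrazone | C/C(CCCC#C)=N\N(C)C | intermediate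
8 | dilithio azaenolate of 7 (lithium acetylide and N-lithio ene-hydrazide, not isolated) | [Li]C#CCCCC(=C)N([Li])N(C)C | intermediate
9 | (R)-1-[(tert-butyldiphenylsilyl)oxy]-6-(2,2-dimethylhydrazinylidene)undec-10-yn-3-ol (hydroxy hydrazone, C=N geometry not defined, not isolated) | C#CCCCC(=NN(C)C)CC[C@@H](O)CCO[Si](c1ccccc1)(c1ccccc1)C(C)(C)C | intermediate
10 | (R)-1-[(tert-butyldiphenylsilyl)oxy]-3-hydroxyundec-10-yn-6-one | C#CCCCC(=O)CC[C@@H](O)CCO[Si](c1ccccc1)(c1ccccc1)C(C)(C)C | intermediate
11 | (R)-1-[(tert-butyldiphenylsilyl)oxy]-6-oxoundec-10-yn-3-yl methanesulfonate | C#CCCCC(=O)CC[C@@H](OS(C)(=O)=O)CCO[Si](c1ccccc1)(c1ccccc1)C(C)(C)C | intermediate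
12 | (R)-1-[(tert-butyldiphenylsilyl)oxy]-6,6-dimethoxyundec-10-yn-3-yl methanesulfonate | C#CCCCC(OC)(OC)CC[C@@H](OS(C)(=O)=O)CCO[Si](c1ccccc1)(c1ccccc1)C(C)(C)C | intermediate
13 | 2,3-dimethylbut-2-ene | CC(C)=C(C)C | starting material
14 | 2-hydroperoxy-2-methoxypropane | COC(C)(C)OO | intermediate
15 | (S)-tert-butyl({6,6-dimethoxy-3-[(2-methoxypropan-2-yl)peroxy]undec-10-yn-1-yl}oxy)diphenylsilane | C#CCCCC(OC)(OC)CC[C@H](OOC(C)(C)OC)CCO[Si](c1ccccc1)(c1ccccc1)C(C)(C)C | intermediate
16 | (S)-1-[(tert-butyldiphenylsilyl)oxy]-3-hydroperoxyundec-10-yn-6-one | C#CCCCC(=O)CC[C@H](OO)CCO[Si](c1ccccc1)(c1ccccc1)C(C)(C)C | intermediate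
17 | (6S)-6-{2-[(tert-butyldiphenylsilyl)oxy]ethyl}-3-(pent-4-yn-1-yl)-1,2-dioxan-3-ol (cyclic peroxyhemiketal, both C3 epimers, not isolated) | OC1(CCCC#C)CC[C@@H](CCO[Si](c2ccccc2)(c2ccccc2)C(C)(C)C)OO1 | intermediate
18 | tert-butyl{2-[(3S,6R)-6-methoxy-6-(pent-4-yn-1-yl)-1,2-dioxan-3-yl]ethoxy}diphenylsilane | CO[C@@]1(CCCC#C)CC[C@@H](CCO[Si](c2ccccc2)(c2ccccc2)C(C)(C)C)OO1 | intermediate
19 | dec-9-yn-1-ol | OCCCCCCCCC#C | starting material
20 | (E)-alkenylzirconocene chloride carrying the zirconocene chloride alkoxide, Cp2Zr(Cl)–O(CH2)8CH=CH–Zr(Cl)Cp2 (Cp drawn σ-bonded, not isolated) | Cl[Zr](OCCCCCCCC/C=C/[Zr](Cl)(C1C=CC=C1)C1C=CC=C1)(C1C=CC=C1)C1C=CC=C1 | intermediate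
21 | (E)-10-iododec-9-en-1-ol | OCCCCCCCC/C=C/I | intermediate
22 | (E)-10-iododec-9-enal | O=CCCCCCCC/C=C/I | intermediate
23 | (E)-11-iodoundec-10-en-2-ol (racemic) | CC(O)CCCCCCC/C=C/I | intermediate
24 | (E)-11-iodoundec-10-en-2-one | CC(=O)CCCCCCC/C=C/I | intermediate
25 | tert-butyl(2-{(3S,6R)-6-methoxy-6-[(6E)-15-oxohexadec-6-en-4-yn-1-yl]-1,2-dioxan-3-yl}ethoxy)diphenylsilane | CO[C@@]1(CCCC#C/C=C/CCCCCCCC(C)=O)CC[C@@H](CCO[Si](c2ccccc2)(c2ccccc2)C(C)(C)C)OO1 | intermediate
26 | 2-{(3S,6R)-6-methoxy-6-[(6E)-15-oxohexadec-6-en-4-yn-1-yl]-1,2-dioxan-3-yl}ethan-1-ol | CO[C@@]1(CCCC#C/C=C/CCCCCCCC(C)=O)CC[C@@H](CCO)OO1 | intermediate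
27 | 2-{(3S,6R)-6-methoxy-6-[(6E)-15-oxohexadec-6-en-4-yn-1-yl]-1,2-dioxan-3-yl}acetaldehyde (not isolated) | CO[C@@]1(CCCC#C/C=C/CCCCCCCC(C)=O)CC[C@@H](CC=O)OO1 | intermediate
28 | 2-{(3S,6R)-6-methoxy-6-[(6E)-15-oxohexadec-6-en-4-yn-1-yl]-1,2-dioxan-3-yl}acetic acid | CO[C@@]1(CCCC#C/C=C/CCCCCCCC(C)=O)CC[C@@H](CC(=O)O)OO1 | target

Total step count: 18.
Longest linear sequence: 12 steps from 1 (steps 1, 2, 3, 5, 6, 7, 9, 10, 11, 16, 17, 18).

Steps most likely to fail

1. Step 9. Substitution at the secondary carbon may be slow, E2 elimination may compete, and ionisation of the mesylate assisted by a ketal oxygen would erode the inversion. The fallback delivers the peroxide intramolecularly, setting out from 12 and coming back at 18. Urea–hydrogen peroxide with catalytic acid in Et2O/MeOH should exchange one methoxy group of 12 for a hydroperoxy group, giving (3R)-1-[(tert-butyldiphenylsilyl)oxy]-6-hydroperoxy-6-methoxyundec-10-yn-3-yl methanesulfonate F1 as a C6 epimer mixture. KOt-Bu with 18-crown-6 in THF should then close the ring by 6-exo-tet SN2 displacement of the mesylate with inversion at C3. This should give 18 together with its C6 epimer tert-butyl{2-[(3S,6S)-6-methoxy-6-(pent-4-yn-1-yl)-1,2-dioxan-3-yl]ethoxy}diphenylsilane F2, which the conditions of step 11 should equilibrate into 18. In this variant the ring bond formed is C3–O2 and the acid equilibration is kept only for setting C6.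

2. Step 11. The equilibrium may not drain cleanly to one compound (open-chain ketal or the trans epimer persisting), and long exposure to protic acid may cause loss of the silyl ether or acid-promoted decay of the hydroperoxide. The fallback replaces protic equilibration by an aprotic, kinetically controlled substitution, setting out from 16 and coming back at 18. Silylation of the ring–chain mixture with N,O-bis(trimethylsilyl)acetamide in CH2Cl2 should give mainly tert-butyl(2-{(3S)-6-(pent-4-yn-1-yl)-6-[(trimethylsilyl)oxy]-1,2-dioxan-3-yl}ethoxy)diphenylsilane F3. Catalytic TMSOTf with methoxytrimethylsilane at −78 °C should ionise it at C6, and axial capture of the peroxycarbenium ion should give 18. This is the known Lewis-acid-mediated substitution at peroxyketal carbons.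

3. Step 16. Palladium(0) or free phosphine may cleave the O–O bond, the amine may trigger fragmentation of the peroxide, and oxidative homocoupling may consume the alkyne. The fallback moves the coupling ahead of peroxide introduction, setting out from 12 and 24 and coming back at 25.
   - Sonogashira coupling under the conditions of step 16 should give (3R,12E)-1-[(tert-butyldiphenylsilyl)oxy]-6,6-dimethoxy-21-oxodocos-12-en-10-yn-3-yl methanesulfonate F4.
   - Displacement with 14 and CsOH·H2O as in step 9 should give (3S,12E)-1-[(tert-butyldiphenylsilyl)oxy]-6,6-dimethoxy-3-[(2-methoxypropan-2-yl)peroxy]docos-12-en-10-yn-21-one F5.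
   - Aqueous acetic acid as in step 10 should give (3S,12E)-1-[(tert-butyldiphenylsilyl)oxy]-3-hydroperoxydocos-12-en-10-yne-6,21-dione F6.
   - The conditions of step 11 should then close F6 to 25. The remote methyl ketone is a spectator, and any dimethyl ketal formed there is returned to the ketone by a mildly acidic aqueous work-up.

Further compounds
F1 | step 9 | (3R)-1-[(tert-butyldiphenylsilyl)oxy]-6-hydroperoxy-6-methoxyundec-10-yn-3-yl methanesulfonate (C6 epimers) | C#CCCCC(OC)(OO)CC[C@@H](OS(C)(=O)=O)CCO[Si](c1ccccc1)(c1ccccc1)C(C)(C)C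
F2 | step 9 | tert-butyl{2-[(3S,6S)-6-methoxy-6-(pent-4-yn-1-yl)-1,2-dioxan-3-yl]ethoxy}diphenylsilane | CO[C@]1(CCCC#C)CC[C@@H](CCO[Si](c2ccccc2)(c2ccccc2)C(C)(C)C)OO1
F3 | step 11 | tert-butyl(2-{(3S)-6-(pent-4-yn-1-yl)-6-[(trimethylsilyl)oxy]-1,2-dioxan-3-yl}ethoxy)diphenylsilane (C6 epimers) | C[Si](C)(C)OC1(CCCC#C)CC[C@@H](CCO[Si](c2ccccc2)(c2ccccc2)C(C)(C)C)OO1
F4 | step 16 | (3R,12E)-1-[(tert-butyldiphenylsilyl)oxy]-6,6-dimethoxy-21-oxodocos-12-en-10-yn-3-yl methanesulfonate | CC(=O)CCCCCCC/C=C/C#CCCCC(OC)(OC)CC[C@@H](OS(C)(=O)=O)CCO[Si](c1ccccc1)(c1ccccc1)C(C)(C)C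
F5 | step 16 | (3S,12E)-1-[(tert-butyldiphenylsilyl)oxy]-6,6-dimethoxy-3-[(2-methoxypropan-2-yl)peroxy]docos-12-en-10-yn-21-one | CC(=O)CCCCCCC/C=C/C#CCCCC(OC)(OC)CC[C@H](OOC(C)(C)OC)CCO[Si](c1ccccc1)(c1ccccc1)C(C)(C)C
F6 | step 16 | (3S,12E)-1-[(tert-butyldiphenylsilyl)oxy]-3-hydroperoxydocos-12-en-10-yne-6,21-dione | CC(=O)CCCCCCC/C=C/C#CCCCC(=O)CC[C@H](OO)CCO[Si](c1ccccc1)(c1ccccc1)C(C)(C)C
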